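**Retrosynthetic overview**

1. Ring A is closed last, at C2–C3, by a type 2 intramolecular carbonyl-ene reaction of an (R)-α-bromo aldehyde onto an isopropenyl group; this sets the cis bromohydrin and the exocyclic methylene. The bromine comes from enamine catalysis.
2. Ring B chlorohydrin comes from an α-methylene ketone (nucleophilic epoxidation, chloride opening); the aldehyde comes from anti-Markovnikov Wacker oxidation of a vinyl group.
3. The spiro carbon and its bond to the CMe2 carbon come from an anionic oxy-Cope rearrangement of (S)-1-prenyl-3-isopropenylcyclohex-2-en-1-ol, with chirality transfer from the carbinol.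
4. The carbinol comes from catalytic asymmetric prenylboration of 3-isopropenylcyclohex-2-enone, made from 3-ethoxycyclohex-2-enone and isopropenylmagnesium bromide.
5. Ring order: ring B is carried from the cyclohexenone starting material; ring A is closed in the final one-pot operation. No single operation in this route closes two rings.

Assumption: the SMILES is read as the (3S,6R,9S,10R) enantiomer, and boronate 5 is bought (otherwise one step from prenylmagnesium chloride and 2-isopropoxy-4,4,5,5-tetramethyl-1,3,2-dioxaborolane).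

**Route**

Step 1
Reactants: 1 3-ethoxycyclohex-2-en-1-one; 2 isopropenylmagnesium bromide
Product: 4 3-(prop-1-en-2-yl)cyclohex-2-en-1-one, via carbinol adduct 3 (not isolated)
Conditions: CH2=C(CH3)MgBr, THF, 0 °C; then 1 M HCl, rt
Reagents that add atoms: none
Why: Stork–Danheiser sequence, in which 1,2-addition to the vinylogous ester and acid hydrolysis/dehydration give the transposed 3-substituted enone with no stereocentre.

Step 2
Reactants: 4 3-(prop-1-en-2-yl)cyclohex-2-en-1-one; 5 4,4,5,5-tetramethyl-2-(2-methylbut-3-en-2-yl)-1,3,2-dioxaborolane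
Product: 6 (1S)-1-(3-methylbut-2-en-1-yl)-3-(prop-1-en-2-yl)cyclohex-2-en-1-ol
Conditions: 5 (1.5 equiv), (S)-3,3'-dibromo-1,1'-bi-2-naphthol (15 mol %), t-BuOH, PhCF3, rt; aq. NaHCO3
Reagents that add atoms: none
Why: Chiral-diol-catalysed ketone allylboration through a closed six-membered transition state gives 1,2-addition with allyl transposition (boron on CMe2, so the CH2 terminus bonds and the linear prenyl carbinol results), and the diol sets the (S)-carbinol (catalyst enantiomer chosen accordingly).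

Step 3
Reactants: 6 (1S)-1-(3-methylbut-2-en-1-yl)-3-(prop-1-en-2-yl)cyclohex-2-en-1-ol
Product: 8 (3R)-3-(2-methylbut-3-en-2-yl)-3-(prop-1-en-2-yl)cyclohexan-1-one, via potassium enolate 7 (not isolated)
Conditions: KH, 18-crown-6, THF, 0 to 50 °C; then sat. aq. NH4Cl
Reagents that add atoms: none
Why: Anionic oxy-Cope [3,3] rearrangement, in which the prenyl group migrates suprafacially across the cyclohexenyl unit so that the carbinol configuration is transferred to the new quaternary carbon (R), the CMe2–C bond forms, and the C–O becomes the ring B ketone.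

Step 4
Reactants: 8 (3R)-3-(2-methylbut-3-en-2-yl)-3-(prop-1-en-2-yl)cyclohexan-1-one; 9 N,N-dimethylmethaniminium iodide
Product: 12 (5R)-5-(2-methylbut-3-en-2-yl)-2-methylidene-5-(prop-1-en-2-yl)cyclohexan-1-one, via Mannich base 10 (not isolated), via methiodide 11 (not isolated)
Conditions: LiN(iPr)2, THF, −78 °C; 9, −78 to 0 °C; MeI, rt; aq. NaHCO3
Reagents that add atoms: none
Why: Eschenmoser methylenation, in which kinetic deprotonation takes the less hindered α-CH2 (the other α-carbon is neopentylic), followed by Mannich reaction and Hofmann-type elimination.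

Step 5
Reactants: 12 (5R)-5-(2-methylbut-3-en-2-yl)-2-methylidene-5-(prop-1-en-2-yl)cyclohexan-1-one
Product: 14 (2S,5R)-2-(chloromethyl)-2-hydroxy-5-(2-methylbut-3-en-2-yl)-5-(prop-1-en-2-yl)cyclohexan-1-one, via spiro-epoxide 13 (not isolated)
Conditions: 30% H2O2, NaOH (cat.), MeOH, 0 °C; extractive work-up; LiCl, AcOH, THF, rt
Reagents that add atoms: hydrogen peroxide, OO; lithium chloride, [Li+].[Cl-]
Why: Weitz–Scheffer nucleophilic epoxidation with axial C–O bond formation, expected trans to the axial isopropenyl group and cis to the equatorial tert-alkyl group, followed by SN2 opening by chloride at the CH2 carbon so the tertiary C–O bond and its configuration are kept.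

Step 6
Reactants: 14 (2S,5R)-2-(chloromethyl)-2-hydroxy-5-(2-methylbut-3-en-2-yl)-5-(prop-1-en-2-yl)cyclohexan-1-one
Product: 15 3-[(1R,4S)-4-(chloromethyl)-4-hydroxy-3-oxo-1-(prop-1-en-2-yl)cyclohexyl]-3-methylbutanal
Conditions: PdCl2(PhCN)2 (10 mol %), CuCl2·2H2O (10 mol %), AgNO2 (5 mol %), t-BuOH/MeNO2, O2 (1 atm), rt
Reagents that add atoms: dioxygen, O=O
Why: Nitrite-modified aldehyde-selective Wacker oxidation of the monosubstituted vinyl group on a quaternary carbon, which leaves the 1,1-disubstituted isopropenyl group untouched.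

Step 7
Reactants: 15 3-[(1R,4S)-4-(chloromethyl)-4-hydroxy-3-oxo-1-(prop-1-en-2-yl)cyclohexyl]-3-methylbutanal
Product: 17 (3S,6R,9S,10R)-10-bromo-3-(chloromethyl)-3,9-dihydroxy-11,11-dimethyl-7-methylidenespiro[5.5]undecan-2-one, via bromo aldehyde 16 (not isolated)
Conditions: (2S,5S)-2,5-diphenylpyrrolidine (20 mol %), PhCO2H (20 mol %), 4,4-dibromo-2,6-di-tert-butylcyclohexa-2,5-dien-1-one (1.05 equiv), CH2Cl2/pentane, −40 °C; cold silica plug; Me2AlCl (3.5 equiv), CH2Cl2, −78 to −30 °C; 1 M HCl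
Reagents that add atoms: 4,4-dibromo-2,6-di-tert-butylcyclohexa-2,5-dien-1-one, CC(C)(C)C1=CC(Br)(Br)C=C(C(C)(C)C)C1=O
Why: Enamine-catalysed α-bromination sets the (R)-C–Br centre by catalyst control (the catalyst enantiomer that gives (2R)-16 is used), and the Me2AlCl-promoted type 2 intramolecular carbonyl-ene reaction then closes ring A through a chair with equatorial Br and axial carbonyl oxygen, giving the cis bromohydrin and the exocyclic methylene.

**Compound list**

1 | 3-ethoxycyclohex-2-en-1-one | CCOC1=CC(=O)CCC1 | starting material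
2 | isopropenylmagnesium bromide | CC(=C)[Mg]Br | starting material
3 | 3-ethoxy-1-(prop-1-en-2-yl)cyclohex-2-en-1-ol (carbinol adduct, racemic) | CCOC1=CC(O)(C(C)=C)CCC1 | intermediate
4 | 3-(prop-1-en-2-yl)cyclohex-2-en-1-one | CC(=C)C1=CC(=O)CCC1 | intermediate
5 | 4,4,5,5-tetramethyl-2-(2-methylbut-3-en-2-yl)-1,3,2-dioxaborolane | C=CC(C)(C)B1OC(C)(C)C(C)(C)O1 | starting material
6 | (1S)-1-(3-methylbut-2-en-1-yl)-3-(prop-1-en-2-yl)cyclohex-2-en-1-ol | CC(C)=CC[C@]1(O)C=C(C(C)=C)CCC1 | intermediate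
7 | potassium (3R)-3-(2-methylbut-3-en-2-yl)-3-(prop-1-en-2-yl)cyclohex-1-en-1-olate | C=CC(C)(C)[C@]1(C(C)=C)CCCC([O-])=C1.[K+] | intermediate
8 | (3R)-3-(2-methylbut-3-en-2-yl)-3-(prop-1-en-2-yl)cyclohexan-1-one | C=CC(C)(C)[C@]1(C(C)=C)CCCC(=O)C1 | intermediate
9 | N,N-dimethylmethaniminium iodide (Eschenmoser's salt) | C[N+](C)=C.[I-] | starting material
10 | (5R)-2-[(dimethylamino)methyl]-5-(2-methylbut-3-en-2-yl)-5-(prop-1-en-2-yl)cyclohexan-1-one (epimers at C2) | C=CC(C)(C)[C@]1(C(C)=C)CCC(CN(C)C)C(=O)C1 | intermediate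
11 | trimethyl{[(4R)-4-(2-methylbut-3-en-2-yl)-2-oxo-4-(prop-1-en-2-yl)cyclohexyl]methyl}ammonium iodide | C=CC(C)(C)[C@]1(C(C)=C)CCC(C[N+](C)(C)C)C(=O)C1.[I-] | intermediate
12 | (5R)-5-(2-methylbut-3-en-2-yl)-2-methylidene-5-(prop-1-en-2-yl)cyclohexan-1-one | C=CC(C)(C)[C@]1(C(C)=C)CCC(=C)C(=O)C1 | intermediate
13 | (3R,6R)-6-(2-methylbut-3-en-2-yl)-6-(prop-1-en-2-yl)-1-oxaspiro[2.5]octan-4-one | C=CC(C)(C)[C@]1(C(C)=C)CC[C@@]2(CO2)C(=O)C1 | intermediate
14 | (2S,5R)-2-(chloromethyl)-2-hydroxy-5-(2-methylbut-3-en-2-yl)-5-(prop-1-en-2-yl)cyclohexan-1-one | C=CC(C)(C)[C@]1(C(C)=C)CC[C@@](O)(CCl)C(=O)C1 | intermediate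
15 | 3-[(1R,4S)-4-(chloromethyl)-4-hydroxy-3-oxo-1-(prop-1-en-2-yl)cyclohexyl]-3-methylbutanal | O=CCC(C)(C)[C@]1(C(C)=C)CC[C@@](O)(CCl)C(=O)C1 | intermediate
16 | (2R)-2-bromo-3-[(1R,4S)-4-(chloromethyl)-4-hydroxy-3-oxo-1-(prop-1-en-2-yl)cyclohexyl]-3-methylbutanal | O=C[C@H](Br)C(C)(C)[C@]1(C(C)=C)CC[C@@](O)(CCl)C(=O)C1 | intermediate
17 | (3S,6R,9S,10R)-10-bromo-3-(chloromethyl)-3,9-dihydroxy-11,11-dimethyl-7-methylidenespiro[5.5]undecan-2-one | C=C1C[C@H](O)[C@H](Br)C(C)(C)[C@@]12CC[C@@](O)(CCl)C(=O)C2 | target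

**Totals**

Total step count: 7. Longest linear sequence: 7 steps (1 → 17).

**Three steps most likely to fail**

Step 2 (asymmetric prenylboration of a hindered dienone; slow reaction or low ee). The fallback sets out from 4 and comes back at 8. Prenylbarium chloride, (CH3)2C=CHCH2BaCl (from prenyl chloride and Ba made from BaI2 and lithium biphenylide), adds through its CH2 terminus to give racemic 1-(3-methylbut-2-en-1-yl)-3-(prop-1-en-2-yl)cyclohex-2-en-1-ol F1. The oxy-Cope conditions of step 3 convert it into racemic 3-(2-methylbut-3-en-2-yl)-3-(prop-1-en-2-yl)cyclohexan-1-one F2. This is resolved through its ketals with (2R,3R)-butane-2,3-diol (TsOH, benzene, water removal): the ketal of the (R)-ketone, (2R,3R,7R)-2,3-dimethyl-7-(2-methylbut-3-en-2-yl)-7-(prop-1-en-2-yl)-1,4-dioxaspiro[4.5]decane F3, is separated and hydrolysed (1 M HCl, acetone) to 8.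

Step 3 (oxy-Cope joining two fully substituted carbons; retro-allylation or 1,3-shift of the potassium alkoxide may compete). The fallback sets out from 1 and comes back at 8. Prenylmagnesium chloride, (CH3)2C=CHCH2MgCl, adds to 1 through its CMe2 terminus and acid hydrolysis gives 3-(2-methylbut-3-en-2-yl)cyclohex-2-en-1-one F4. A Cu(OTf)2/chiral phosphoramidite-catalysed conjugate addition of dimethyl(isopropenyl)aluminium (from 2 and Me2AlCl) then builds the quaternary carbon and gives 8 directly.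

Step 7 (one-pot bromination and ene closure on a very hindered aldehyde beside the α-hydroxy ketone; epimerisation, HBr loss or chelation of the Lewis acid by ring B). The fallback sets out from 8 and comes back at 17; it closes ring A before ring B is oxidised.
- Wacker oxidation as in step 6 gives 3-methyl-3-[(1R)-3-oxo-1-(prop-1-en-2-yl)cyclohexyl]butanal F5.
- The conditions of step 7 give (2R)-2-bromo-3-methyl-3-[(1R)-3-oxo-1-(prop-1-en-2-yl)cyclohexyl]butanal F6 and then (6R,9S,10R)-10-bromo-9-hydroxy-11,11-dimethyl-7-methylidenespiro[5.5]undecan-2-one F7.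
- Methylenation with (CH2O)n and iPr2NH·CF3CO2H (THF, reflux) gives (6R,9S,10R)-10-bromo-9-hydroxy-11,11-dimethyl-3,7-dimethylidenespiro[5.5]undecan-2-one F8.
- H2O2/NaOH gives the ring B spiro-epoxide of 17 F9, and LiCl/AcOH opens it to 17.

**Further compounds**

F1 | step 2 | racemic 1-(3-methylbut-2-en-1-yl)-3-(prop-1-en-2-yl)cyclohex-2-en-1-ol | CC(C)=CCC1(O)C=C(C(C)=C)CCC1
F2 | step 2 | racemic 3-(2-methylbut-3-en-2-yl)-3-(prop-1-en-2-yl)cyclohexan-1-one | C=CC(C)(C)C1(C(C)=C)CCCC(=O)C1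
F3 | step 2 | (2R,3R,7R)-2,3-dimethyl-7-(2-methylbut-3-en-2-yl)-7-(prop-1-en-2-yl)-1,4-dioxaspiro[4.5]decane | C=CC(C)(C)[C@]1(C(C)=C)CCCC2(O[C@H](C)[C@@H](C)O2)C1
F4 | step 3 | 3-(2-methylbut-3-en-2-yl)cyclohex-2-en-1-one | C=CC(C)(C)C1=CC(=O)CCC1
F5 | step 7 | 3-methyl-3-[(1R)-3-oxo-1-(prop-1-en-2-yl)cyclohexyl]butanal | O=CCC(C)(C)[C@]1(C(C)=C)CCCC(=O)C1
F6 | step 7 | (2R)-2-bromo-3-methyl-3-[(1R)-3-oxo-1-(prop-1-en-2-yl)cyclohexyl]butanal | O=C[C@H](Br)C(C)(C)[C@]1(C(C)=C)CCCC(=O)C1
F7 | step 7 | (6R,9S,10R)-10-bromo-9-hydroxy-11,11-dimethyl-7-methylidenespiro[5.5]undecan-2-one | C=C1C[C@H](O)[C@H](Br)C(C)(C)[C@@]12CCCC(=O)C2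
F8 | step 7 | (6R,9S,10R)-10-bromo-9-hydroxy-11,11-dimethyl-3,7-dimethylidenespiro[5.5]undecan-2-one | C=C1C[C@H](O)[C@H](Br)C(C)(C)[C@@]12CCC(=C)C(=O)C2
F9 | step 7 | ring B spiro-epoxide of 17 (C3 carbon and its CH2 bridged by oxygen) | C=C1C[C@H](O)[C@H](Br)C(C)(C)[C@@]12CC[C@@]3(CO3)C(=O)C2
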